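## Structural features

The target is a pentabrominated diphenyl ether: two benzene rings joined only through one oxygen atom, with no further ring and no stereocentre, so no stereocentres stand next to each other. Ring A (C1–C6) carries the ether oxygen at C1, a hydroxyl at C2 and bromine at C4 and C6. Ring B (C1'–C6') carries the ether oxygen at C1', a hydroxyl at C2' and three contiguous bromines at C4', C5' and C6'. Each ether carbon is flanked by a hydroxyl-bearing carbon and a bromine-bearing carbon, so the C1–O–C1' unit is tetra-ortho-substituted and sits between two electron-poor rings. The real difficulty is to form this crowded ether bond from a weakly nucleophilic oxygen and a deactivated aryl carbon while leaving five C–Br bonds untouched, which argues against CuI-mediated Ullmann coupling, Pd(OAc)2-catalysed etherification and any step that uses n-BuLi. The fragile elements are the C–Br bonds (reduction, halogen–metal exchange, light) and the ortho-hydroxy diaryl ether motif, which under base and heat can close to a dibenzo-p-dioxin by displacement of the C6 or C6' bromine. The two adjacent oxygens of ring B (on C1' and C2') must also be told apart. The key step exploits the C1–C2 unit of ring A: an ether carbon next to a hydroxyl carbon corresponds to the diazo carbon and the carbonyl carbon of an ortho-quinone diazide, so C1 can be turned into a carbenoid centre and the ring re-aromatises as soon as the O–C1 bond exists.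

## Logic of the disconnections

9 to 8: the O–CH3 bond on the C2' oxygen of ring B is added retrosynthetically. Ring B has two neighbouring oxygens and only the one on C1' may become the bridge, so masking the other one makes the bond-forming step unambiguous. Methyl is kept as the mask because hydrogenolysis of a benzyl ether would endanger the C–Br bonds and a silyl group can migrate between catechol oxygens. The demand on the forward step is an ether cleavage that spares five C–Br bonds and the diaryl ether and avoids hot base (dioxin closure).

8 to 5 + 7: the O–C1 bond of ring A is cut. This is the only skeletal bond between the two halves. Cutting it here makes C1 a carbenoid carbon and the ring B oxygen an O–H donor, so that no aryl halide has to be activated and no phenoxide has to attack a hindered ring. The gain is two monocyclic pieces of one to three steps each. The demand is that the carbenoid be captured by a hindered, acidic phenol faster than it rearranges or couples with itself.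

5 to 3 (through 4): the C1=N2 unit is traced back to a C1–NH2 group next to the C2 hydroxyl. The nitrogen marks the future ether carbon with complete positional certainty. The demand is a diazotisation of a weakly basic aminophenol and careful handling of an energetic, light-sensitive product.

3 to 2: the O–CH3 bond on the C2 oxygen of ring A is added. The methyl ether keeps the ring from oxidising during halogenation and leaves the amino group as the only strong director. The demand is a demethylation that does not move or remove bromine.

2 to 1: the C4–Br and C6–Br bonds are cut. Both lie para and ortho to the amino group, the positions where electrophilic substitution occurs naturally, so the pattern of ring A falls out of one operation on a commodity amine. The demand is clean stopping at the dibromide.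

7 to 6: the three C–Br bonds on C4', C5' and C6' are cut. These are the positions para and ortho to the hydroxyl and para to the methoxy group, again the innate pattern. The demand is to stop before the fourth, least activated position reacts.

## Other disconnections considered

Alternative 1: The cut runs through ring B itself. The C1'–C6' and C2'–C3' bonds are broken. C3' to C6' with their three bromines then come from 2,3,4-tribromothiophene 1,1-dioxide A1. C1' and C2' come from the alkyne carbons of 2-[(2,4-dibromo-6-methoxyphenoxy)ethynyl]-4,4,5,5-tetramethyl-1,3,2-dioxaborolane A2, an ynol ether that already carries ring A on oxygen. Forward, a [4+2] cycloaddition of A1 with A2 followed by cheletropic loss of SO2 would give the aryl boronate A3. Oxidation of its C–B bond and cleavage of the methyl ether would follow.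
- In its favour: the crowded ether is never made by a bimolecular attack on a hindered ring, because the congestion arises during aromatisation. The electron-poor diene A1 and the electron-rich ynol ether A2 are electronically matched. Boron marks C2' unambiguously.
- Against it here: A1 has an unsubstituted ring position, and thiophene dioxides of this kind tend to dimerise and need forcing oxidants to prepare. Nothing strongly enforces the required orientation (oxygen-bearing alkyne carbon to the brominated diene terminus). The usual access to an aryl ynol ether boronate such as A2 passes through lithiation with n-BuLi, which would compete with bromine–lithium exchange on ring A.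
- Comparison: on structure the alternative is the better plan for steric reasons, and it is also better in that it avoids a diazo compound. On mechanism it exchanges a chemoselectivity question (insertion against Wolff rearrangement) for a regiochemical one, whereas the chosen plan has its regiochemistry fixed by the diazo carbon. On step economy it is the weaker, needing two steps after the key step and roughly eight to ten in all against six.

Alternative 2: Both C–OH bonds (C2–O and C2'–O) are traced back to C–CHO bonds, so the precursor is the bis-aldehyde 3,5-dibromo-2-(2,3,4-tribromo-6-formylphenoxy)benzaldehyde A4. Forward, a peracid would convert both formyl groups of A4 by aryl migration (Baeyer–Villiger, Dakin type) into the bis-formate A5, which mild methanolysis would turn into the target.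
- In its favour: an ortho-formyl group activates a fluoroarene for nucleophilic aromatic substitution, so the ether bond of A4 could be made by robust, metal-free chemistry. Both hydroxyls are unmasked together, and no BBr3, no diazo compound and no Rh2(OAc)4 are needed. On safety, cost and closeness to established practice for hydroxylated polybromodiphenyl ethers it is the equal or the better of the chosen plan.
- Against it here: both migrating aryl groups are electron-poor, so hydride migration to the carboxylic acids could compete, and it has to be avoided twice in one molecule. The nucleophile for the ether formation would be a tribrominated salicylaldehyde, more hindered and less nucleophilic than 7 and harder to obtain with the right bromine pattern.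
- Comparison: step economy is about equal (five to six steps). Mechanistically the chosen plan makes the ether under neutral conditions with the regiochemistry fixed. The alternative relies on a hot basic substitution, which in this series carries a risk of dioxin closure once a free ortho-hydroxyl is present.

Alternative 3: The cut runs through ring A. The C1–C6 and C2–C3 bonds are broken. The four carbons C3 to C6 then come from the diene of 3,5-dibromo-2H-pyran-2-one A6. C1 and C2 come from the alkyne carbons of 2-[(2,3,4-tribromo-6-methoxyphenoxy)ethynyl]-4,4,5,5-tetramethyl-1,3,2-dioxaborolane A7. Forward, cycloaddition of A6 with A7 and loss of CO2 would give the aryl boronate A8. Oxidation of its C–B bond would lead to 8 itself, so this alternative converges with the chosen route one step before the end.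
- In its favour: A6 is a stable, ambiphilic diene, and cycloaddition of pyrones with alkynylboronates followed by decarboxylation is an established route to aryl boronates. The polarisation is matched: the nucleophilic boron-bearing alkyne carbon of A7 should bond to the electrophilic C6 of A6 and the oxygen-bearing carbon to its C3, which is the required orientation. This regiochemical bias and the absence of a diazo intermediate are points on which it is the equal or the better of the chosen plan.
- Against it here: pyrone–alkyne cycloadditions with CO2 loss normally need high temperature, at which an aryl ynol ether such as A7 is prone to decomposition. Making A7 from 7 again calls for n-BuLi in the presence of three aryl bromides.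
- Comparison: the sequence is longer, about nine steps against six. Structurally it solves the crowding problem more elegantly, but it moves the risk into the preparation and thermal survival of A7. The chosen plan concentrates its risk in one catalytic step with simple, robust precursors.

Key step: step 5

Remark on the chemistry: ring A is numbered from the ether carbon C1 towards the hydroxyl carbon C2, ring B likewise with primes. The bromine patterns of 2 and 7 map onto the target without correction. The only design change is that 5, a potentially energetic diazo compound, is never dried or stored but carried as a cold solution and used as the limiting reagent against an excess of 7.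

## Route

Step 1
Reactants: 1 o-anisidine (2-methoxyaniline)
Product: 2 2,4-dibromo-6-methoxyaniline
Conditions: NBS (2.05 equiv), MeCN, 0 °C to rt
Reagents that add atoms: N-bromosuccinimide, O=C1CCC(=O)N1Br
Why: Electrophilic aromatic bromination; the amino group is the dominant director and sends bromine to its para position and its only free ortho position (the other ortho site holds the methoxy group), which become C4 and C6 of ring A.

Step 2
Reactants: 2 2,4-dibromo-6-methoxyaniline
Product: 3 2-amino-3,5-dibromophenol
Conditions: BBr3 (3 equiv), CH2Cl2, −78 °C to rt; then H2O, aq NaHCO3 to pH 7
Reagents that add atoms: none
Why: BBr3 cleavage of an aryl methyl ether; the excess covers complexation by the amine, and the low temperature avoids the bromine migration or loss that hot mineral acid can cause in ortho/para-bromoanilines.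

Step 3
Reactants: 3 2-amino-3,5-dibromophenol
Product: 5 3,5-dibromo-6-diazocyclohexa-2,4-dien-1-one, via 2,4-dibromo-6-hydroxybenzenediazonium chloride 4 (not isolated)
Conditions: NaNO2 (1.05 equiv), aq HCl, 0 °C; then NaHCO3 to pH 6–7, CH2Cl2 extraction in the dark, MgSO4; solvent exchanged to 1,2-dichloroethane without taking to dryness
Reagents that add atoms: sodium nitrite, [Na+].[O-]N=O
Why: Diazotisation of an ortho-aminophenol; the ortho-hydroxy diazonium ion is a strong acid and gives up its phenolic proton on mild buffering to form the neutral ortho-quinone diazide, the standard preparation of halogenated members of this class, and the cold, dark solution limits both hazard and photochemical Wolff rearrangement.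

Step 4
Reactants: 6 guaiacol (2-methoxyphenol)
Product: 7 4,5,6-tribromoguaiacol (2,3,4-tribromo-6-methoxyphenol)
Conditions: Br2 (3.1 equiv), AcOH, 0 °C to rt; recrystallisation
Reagents that add atoms: bromine, BrBr
Why: Exhaustive electrophilic bromination of the three most activated positions, para and ortho to the hydroxyl (C4, C6) and para to the methoxy group (C5); C3, activated only as an ortho position of the methoxy group and buttressed by it, reacts last, so controlled stoichiometry should stop at the tribromide.

Step 5
Reactants: 5 3,5-dibromo-6-diazocyclohexa-2,4-dien-1-one; 7 4,5,6-tribromoguaiacol (2,3,4-tribromo-6-methoxyphenol)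
Product: 8 3,5-dibromo-2-(2,3,4-tribromo-6-methoxyphenoxy)phenol
Conditions: Rh2(OAc)4 (2 mol %), 7 (2.5 equiv), 4 Å MS, 1,2-dichloroethane, 60–70 °C, dark, slow addition of 5 by syringe pump
Reagents that add atoms: none
Why: Rh2(OAc)4 attacks the diazo carbon of 5 (C1 of ring A), N2 leaves, and the electrophilic rhodium carbenoid, which is equally a rhodium-bound 2-oxidoaryl cation, is captured by the phenolic oxygen of 7 to give a metal-associated oxonium ylide; transfer of the phenolic proton to the neighbouring C2 carbonyl oxygen releases the catalyst and delivers the aromatic 2-aryloxyphenol 8 directly, with aromatisation as the driving force. The closest known reaction type is the Rh2(OAc)4-catalysed O–H insertion of cyclic α-diazo ketones and quinone diazides into alcohols and phenols, applied here to a pair in which both partners are doubly ortho-substituted. No ring is closed and no stereocentre is formed. The site of the new C–O bond is fixed by the diazo carbon, and on ring B only the free hydroxyl can insert because the neighbouring oxygen is methylated. The selectivity needed is O–H insertion over Wolff ring contraction, carbenoid self-coupling and azo coupling: a metal carbenoid instead of a free ketocarbene, exclusion of light, moderate temperature, slow addition of 5 and an excess of the acidic phenol all favour insertion, and 7 has both ortho positions and the para position of its hydroxyl occupied (OMe, Br, Br), so it cannot serve as an azo-coupling partner. The non-aromatic chlorinated solvent removes arene addition as an outlet, the sieves remove water as a competing O–H donor, and no C–Br bond is engaged because no aryl halide activation is involved.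

Step 6
Reactants: 8 3,5-dibromo-2-(2,3,4-tribromo-6-methoxyphenoxy)phenol
Product: 9 3,4,5-tribromo-2-(2,4-dibromo-6-hydroxyphenoxy)phenol
Conditions: BBr3 (3 equiv), CH2Cl2, −78 °C to rt; then H2O (acidic work-up, no base)
Reagents that add atoms: none
Why: BBr3 demethylation, the usual way from methoxylated to hydroxylated polybromodiphenyl ethers; the diaryl ether and the C–Br bonds are inert to it, and the base-free work-up avoids phenoxide-driven dioxin closure.

## Compound list

1 | o-anisidine (2-methoxyaniline) | COc1ccccc1N | starting material
2 | 2,4-dibromo-6-methoxyaniline | COc1cc(Br)cc(Br)c1N | intermediate
3 | 2-amino-3,5-dibromophenol | Nc1c(O)cc(Br)cc1Br | intermediate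
4 | 2,4-dibromo-6-hydroxybenzenediazonium chloride | Oc1cc(Br)cc(Br)c1[N+]#N.[Cl-] | intermediate (not isolated)
5 | 3,5-dibromo-6-diazocyclohexa-2,4-dien-1-one | O=C1C=C(Br)C=C(Br)C1=[N+]=[N-] | intermediate
6 | guaiacol (2-methoxyphenol) | COc1ccccc1O | starting material
7 | 4,5,6-tribromoguaiacol (2,3,4-tribromo-6-methoxyphenol) | COc1cc(Br)c(Br)c(Br)c1O | intermediate
8 | 3,5-dibromo-2-(2,3,4-tribromo-6-methoxyphenoxy)phenol | Oc1cc(Br)cc(Br)c1Oc1c(OC)cc(Br)c(Br)c1Br | intermediate
9 | 3,4,5-tribromo-2-(2,4-dibromo-6-hydroxyphenoxy)phenol | Oc1cc(Br)cc(Br)c1Oc1c(O)cc(Br)c(Br)c1Br | target

## Step count and least certain steps

Total step count: 6. Longest linear sequence: 5 steps (steps 1, 2, 3, 5 and 6); step 4 is the single step of the second branch.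

Step 5 (key step). The most likely failure is slow capture of the carbenoid by the hindered, weakly nucleophilic phenol oxygen. The diazide would then be consumed by thermal Wolff ring contraction, by carbenoid self-coupling, or by azo coupling onto the free ortho and para positions of the product phenol. Formation of the carbenoid at a diazo carbon flanked by a bromine may itself be sluggish. The fallback leaves carbenoid chemistry and sets out from 7. Deprotonated by K2CO3 in DMF at 80 °C, 7 should displace fluoride from 3,5-dibromo-2-fluorobenzaldehyde F1 in an aldehyde-activated nucleophilic aromatic substitution to give 3,5-dibromo-2-(2,3,4-tribromo-6-methoxyphenoxy)benzaldehyde F2. Baeyer–Villiger (Dakin-type) oxidation with mCPBA in CH2Cl2 should convert the formyl group into 3,5-dibromo-2-(2,3,4-tribromo-6-methoxyphenoxy)phenyl formate F3. Brief methanolysis (catalytic K2CO3, MeOH, 0 °C) should release the phenol, returning to the route at 8.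

Step 3. Incomplete diazotisation of the weakly basic, poorly soluble aminophenol could lead to coupling between the diazonium ion and unreacted amine. The diazide may also decay during neutralisation, extraction and solvent exchange. The fallback sets out from 3 and avoids aqueous handling of the neutral diazide. Anhydrous diazotisation with tert-butyl nitrite and HBF4·OEt2 in THF at −10 °C, followed by precipitation with ether, should give 2,4-dibromo-6-hydroxybenzenediazonium tetrafluoroborate F4 as a salt that can be filtered and kept cold. Immediately before the insertion this salt is stirred with solid NaHCO3 and MgSO4 in 1,2-dichloroethane and filtered, which returns to the route at 5 as a fresh solution.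

Step 4. Bromination may not stop cleanly at three bromines. Under-bromination at C5 together with over-bromination at C3 would give a mixture that is hard to separate by crystallisation. The fallback sets out from 6 and installs the bromines in two regiochemically separate stages. Acetylation (Ac2O, catalytic DMAP) should give 2-methoxyphenyl acetate F5, in which the methoxy group is the stronger director. Bromination with NBS in MeCN should then place the first bromine para to it, giving 5-bromo-2-methoxyphenyl acetate F6. Methanolysis (K2CO3, MeOH) should release 5-bromo-2-methoxyphenol F7, and Br2 (2 equiv, AcOH) should fill the para and ortho positions of the free hydroxyl, returning to the route at 7.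

Steps 1, 2 and 6 are standard operations on this compound class and are not expected to limit the route.

## Further compounds

F1 | step 5 | 3,5-dibromo-2-fluorobenzaldehyde | O=Cc1cc(Br)cc(Br)c1F
F2 | step 5 | 3,5-dibromo-2-(2,3,4-tribromo-6-methoxyphenoxy)benzaldehyde | O=Cc1cc(Br)cc(Br)c1Oc1c(OC)cc(Br)c(Br)c1Br
F3 | step 5 | 3,5-dibromo-2-(2,3,4-tribromo-6-methoxyphenoxy)phenyl formate | O=COc1cc(Br)cc(Br)c1Oc1c(OC)cc(Br)c(Br)c1Br
F4 | step 3 | 2,4-dibromo-6-hydroxybenzenediazonium tetrafluoroborate | Oc1cc(Br)cc(Br)c1[N+]#N.F[B-](F)(F)F
F5 | step 4 | 2-methoxyphenyl acetate | COc1ccccc1OC(C)=O
F6 | step 4 | 5-bromo-2-methoxyphenyl acetate | COc1ccc(Br)cc1OC(C)=O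
F7 | step 4 | 5-bromo-2-methoxyphenol | COc1ccc(Br)cc1O
A1 | alternative 1 | 2,3,4-tribromothiophene 1,1-dioxide | O=S1(=O)C(Br)=C(Br)C(Br)=C1
A2 | alternative 1 | 2-[(2,4-dibromo-6-methoxyphenoxy)ethynyl]-4,4,5,5-tetramethyl-1,3,2-dioxaborolane | COc1cc(Br)cc(Br)c1OC#CB1OC(C)(C)C(C)(C)O1
A3 | alternative 1 | 2-[3,4,5-tribromo-2-(2,4-dibromo-6-methoxyphenoxy)phenyl]-4,4,5,5-tetramethyl-1,3,2-dioxaborolane | COc1cc(Br)cc(Br)c1Oc1c(Br)c(Br)c(Br)cc1B1OC(C)(C)C(C)(C)O1
A4 | alternative 2 | 3,5-dibromo-2-(2,3,4-tribromo-6-formylphenoxy)benzaldehyde | O=Cc1cc(Br)cc(Br)c1Oc1c(C=O)cc(Br)c(Br)c1Br
A5 | alternative 2 | 3,5-dibromo-2-[2,3,4-tribromo-6-(formyloxy)phenoxy]phenyl formate | O=COc1cc(Br)cc(Br)c1Oc1c(OC=O)cc(Br)c(Br)c1Br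
A6 | alternative 3 | 3,5-dibromo-2H-pyran-2-one | O=C1OC=C(Br)C=C1Br
A7 | alternative 3 | 2-[(2,3,4-tribromo-6-methoxyphenoxy)ethynyl]-4,4,5,5-tetramethyl-1,3,2-dioxaborolane | COc1cc(Br)c(Br)c(Br)c1OC#CB1OC(C)(C)C(C)(C)O1
A8 | alternative 3 | 2-[3,5-dibromo-2-(2,3,4-tribromo-6-methoxyphenoxy)phenyl]-4,4,5,5-tetramethyl-1,3,2-dioxaborolane | COc1cc(Br)c(Br)c(Br)c1Oc1c(Br)cc(Br)cc1B1OC(C)(C)C(C)(C)O1
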